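**Plan**

- Retrosynthetic cuts: O1–C2 of the pyranone ring (ring C, closed last); the epoxide of a chalcone; C2–C3 as the enone C=C (Claisen–Schmidt); C4–C4a (acylation of an aryllithium); C8–prenyl (allylation of an aryllithium); C8a–O1 (C–H borylation/oxidation of a 2-methoxyresorcinol ether).
- Forward order: ring A is built up to a hexasubstituted acetophenone in which only the future O1 carries a mild-acid-labile 1-ethoxyethyl (EE) acetal, while O5 and O7 carry MOM. Condensation with EE-protected salicylaldehyde joins ring B, the enone is epoxidised, ring C is closed, and the MOM groups are removed.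
- Enabling feature: the phenol on C2' of ring B is ortho to C2, so ring B plus C2 can become an ortho-quinone methide (O=C2'–C1'=C2). This erases and re-sets C2 while C3 stays fixed; the trans-diequatorial 2-aryl/3-hydroxy pyranone is the sink.
- Stereochemistry: C3 (R) comes from the poly-L-leucine (Juliá–Colonna) epoxidation (epoxide Cα). C2 (R) comes from the C3-controlled, stereoconvergent ring closure.

Key step: step 9

Remark: the acetal carbons of the EE groups form without stereocontrol. Compounds 5–9 and 11–13 are carried as mixtures at these centres (left unassigned in the SMILES); this is without consequence because both EE groups leave in step 9.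
Remark: aryllithiums 6 and 8 are written as monomers.

**Route**

Step 1
Reactants: 1 2-methoxyresorcinol (2-methoxybenzene-1,3-diol)
Product: 2 2-methoxy-1,3-bis(methoxymethoxy)benzene
Conditions: NaH (2.4 equiv), MOMCl (2.4 equiv), DMF, 0 °C → rt
Reagents that add atoms: chloromethyl methyl ether (MOMCl), COCCl
Why: Williamson-type O-alkylation of both phenoxides installs base-stable MOM ethers that later serve as directed-metalation groups; no stereocenter is formed.

Step 2
Reactants: 2 2-methoxy-1,3-bis(methoxymethoxy)benzene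
Product: 4 4-methoxy-3,5-bis(methoxymethoxy)phenol, via aryl pinacol boronate 3 (not isolated)
Conditions: [Ir(OMe)(cod)]2 (1.5 mol %), dtbpy (3 mol %), B2pin2 (0.6 equiv), THF, 80 °C; then aq NaOH, 30% H2O2, 0 °C → rt
Reagents that add atoms: bis(pinacolato)diboron, CC1(C)OB(OC1(C)C)B1OC(C)(C)C(C)(C)O1 (boron of 3); hydrogen peroxide, OO (oxygen of 4)
Why: sterically governed Ir-catalysed C–H borylation should go to C5, the only C–H without an ortho substituent, and the boronate is oxidised in the same pot (one-pot borylation/oxidation), giving the future O1 as the only free hydroxyl.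

Step 3
Reactants: 4 4-methoxy-3,5-bis(methoxymethoxy)phenol
Product: 5 5-(1-ethoxyethoxy)-2-methoxy-1,3-bis(methoxymethoxy)benzene
Conditions: ethyl vinyl ether (3 equiv), PPTS (5 mol %), CH2Cl2, 0 °C → rt
Reagents that add atoms: ethyl vinyl ether, C=COCC
Why: acid-catalysed addition of the phenol to the vinyl ether marks the future O1 with an acetal that directs metalation, is base-stable, and is cleaved by PPTS under conditions that leave aryl MOM ethers intact.

Step 4
Reactants: 5 5-(1-ethoxyethoxy)-2-methoxy-1,3-bis(methoxymethoxy)benzene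
Product: 7 1-(1-ethoxyethoxy)-4-methoxy-3,5-bis(methoxymethoxy)-2-(3-methylbut-2-en-1-yl)benzene, via aryllithium 6 (not isolated)
Conditions: n-BuLi (1.1 equiv), THF, 0 °C; then CuBr·SMe2 (10 mol %), prenyl bromide (1.3 equiv), −78 °C → rt
Reagents that add atoms: prenyl bromide (1-bromo-3-methylbut-2-ene), CC(C)=CCBr
Why: directed ortho-metalation occurs at one of the two equivalent ring C–H positions, each flanked by the EE and a MOM acetal, and copper-catalysed SN2 allylation of the aryllithium should give the linear prenyl arene.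

Step 5
Reactants: 7 1-(1-ethoxyethoxy)-4-methoxy-3,5-bis(methoxymethoxy)-2-(3-methylbut-2-en-1-yl)benzene
Product: 9 1-[2-(1-ethoxyethoxy)-5-methoxy-4,6-bis(methoxymethoxy)-3-(3-methylbut-2-en-1-yl)phenyl]ethan-1-one, via aryllithium 8 (not isolated)
Conditions: n-BuLi (1.2 equiv), TMEDA (1.2 equiv), THF, −20 → 0 °C; then MeC(O)N(OMe)Me (1.5 equiv), −78 → 0 °C; H2O
Reagents that add atoms: N-methoxy-N-methylacetamide, CC(=O)N(C)OC
Why: directed ortho-metalation at the last ring C–H (between the EE and MOM acetals) followed by Weinreb acylation, whose chelated tetrahedral intermediate prevents over-addition, should give the methyl ketone with the acyl group next to the future O1 and O5.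

Step 6
Reactants: 10 salicylaldehyde (2-hydroxybenzaldehyde)
Product: 11 2-(1-ethoxyethoxy)benzaldehyde
Conditions: ethyl vinyl ether (3 equiv), PPTS (5 mol %), CH2Cl2, rt
Reagents that add atoms: ethyl vinyl ether, C=COCC
Why: the same acid-catalysed vinyl ether addition gives the ring-B phenol the same trigger group as O1, so that both are released together in step 9.

Step 7
Reactants: 9 1-[2-(1-ethoxyethoxy)-5-methoxy-4,6-bis(methoxymethoxy)-3-(3-methylbut-2-en-1-yl)phenyl]ethan-1-one; 11 2-(1-ethoxyethoxy)benzaldehyde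
Product: 12 (E)-1-[2-(1-ethoxyethoxy)-5-methoxy-4,6-bis(methoxymethoxy)-3-(3-methylbut-2-en-1-yl)phenyl]-3-[2-(1-ethoxyethoxy)phenyl]prop-2-en-1-one
Conditions: KOH (5 equiv), EtOH, rt
Reagents that add atoms: none
Why: Claisen–Schmidt aldol condensation with E1cB dehydration should give the E-enone under thermodynamic control, and all acetals are stable to base.

Step 8
Reactants: 12 (E)-1-[2-(1-ethoxyethoxy)-5-methoxy-4,6-bis(methoxymethoxy)-3-(3-methylbut-2-en-1-yl)phenyl]-3-[2-(1-ethoxyethoxy)phenyl]prop-2-en-1-one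
Product: 13 [2-(1-ethoxyethoxy)-5-methoxy-4,6-bis(methoxymethoxy)-3-(3-methylbut-2-en-1-yl)phenyl][(2R,3S)-3-[2-(1-ethoxyethoxy)phenyl]oxiran-2-yl]methanone
Conditions: immobilised poly-L-leucine, urea–H2O2 (1.5 equiv), DBU (1.5 equiv), THF, rt
Reagents that add atoms: hydrogen peroxide (used as its urea adduct), OO
Why: Juliá–Colonna (Weitz–Scheffer-type) nucleophilic epoxidation attacks only the enone, not the electron-rich prenyl alkene, and the poly-L-leucine helix should deliver the (2R,3S)-epoxide, fixing Cα (the future C3) as R.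

Step 9
Reactants: 13 [2-(1-ethoxyethoxy)-5-methoxy-4,6-bis(methoxymethoxy)-3-(3-methylbut-2-en-1-yl)phenyl][(2R,3S)-3-[2-(1-ethoxyethoxy)phenyl]oxiran-2-yl]methanone
Product: 16 (2R,3R)-3-hydroxy-2-(2-hydroxyphenyl)-6-methoxy-5,7-bis(methoxymethoxy)-8-(3-methylbut-2-en-1-yl)-2,3-dihydro-4H-chromen-4-one, via bisphenol epoxide 14 (not isolated), via ortho-quinone methide 15 (not isolated)
Conditions: PPTS (0.2 equiv), EtOH (10 equiv), CH2Cl2, 0 °C → rt; then Et3N (0.5 equiv), 0 °C → rt, argon
Reagents that add atoms: none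
Why: PPTS/EtOH transacetalises only the two EE groups (aryl MOM ethers should survive) to give bisphenol epoxide 14; on buffering with Et3N the ring-B phenol(ate) pushes through C2'–C1' to break the benzylic Cβ–O bond of the epoxide, giving ortho-quinone methide 15 with the Cα–O bond (future C3–OH) untouched, and the chelated C8a phenol adds to the methide carbon. The closest known reaction types are the acid- or base-mediated cyclisation of 2'-hydroxychalcone epoxides to trans-dihydroflavonols, intramolecular oxa-Michael additions to ortho-quinone methides, and the C2 epimerisation of hydroxyaryl dihydroflavonols through quinone methides. Ring C closes by a 6-exo-trig oxa-Michael addition (O1 to C2, with C2=C1' exocyclic); a direct 6-endo-tet opening of the epoxide with inversion at Cβ would lead to the same product. The new stereocenter C2 is controlled by C3: the half-chair with 2-aryl and 3-OH both pseudo-equatorial is favoured kinetically, and any cis isomer can re-open through 15 and drain to the trans (2R,3R) product, so β-epimers, cis/trans epoxide and SN1/SN2 pathways all converge. The step needs O1 rather than O5 to close, which the surviving MOM on O5 secures, and it needs attack at Cβ rather than 5-exo attack at Cα, which the ring-B push secures by making Cβ the electrophile. It also needs C3 to stay intact, so weak base, low temperature and short time are used to suppress tautomerisation of 15 to the achiral enol.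

Step 10
Reactants: 16 (2R,3R)-3-hydroxy-2-(2-hydroxyphenyl)-6-methoxy-5,7-bis(methoxymethoxy)-8-(3-methylbut-2-en-1-yl)-2,3-dihydro-4H-chromen-4-one
Product: 17 floranol, (2R,3R)-3,5,7-trihydroxy-2-(2-hydroxyphenyl)-6-methoxy-8-(3-methylbut-2-en-1-yl)-2,3-dihydro-4H-chromen-4-one
Conditions: 3 M aq HCl, MeOH, rt → 40 °C
Reagents that add atoms: none
Why: acid-catalysed acetal solvolysis (transacetalisation to dimethoxymethane), the standard end-game for MOM-protected prenylflavonoids, should free the 5- and 7-hydroxyls without touching C3, while C2 could at most equilibrate toward the same trans isomer.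

**Compound list**

1 | 2-methoxyresorcinol (2-methoxybenzene-1,3-diol) | COc1c(O)cccc1O | starting material
2 | 2-methoxy-1,3-bis(methoxymethoxy)benzene | COCOc1cccc(OCOC)c1OC | intermediate
3 | 2-[4-methoxy-3,5-bis(methoxymethoxy)phenyl]-4,4,5,5-tetramethyl-1,3,2-dioxaborolane | COCOc1cc(B2OC(C)(C)C(C)(C)O2)cc(OCOC)c1OC | intermediate (not isolated)
4 | 4-methoxy-3,5-bis(methoxymethoxy)phenol | COCOc1cc(O)cc(OCOC)c1OC | intermediate
5 | 5-(1-ethoxyethoxy)-2-methoxy-1,3-bis(methoxymethoxy)benzene | CCOC(C)Oc1cc(OCOC)c(OC)c(OCOC)c1 | intermediate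
6 | [2-(1-ethoxyethoxy)-5-methoxy-4,6-bis(methoxymethoxy)phenyl]lithium | CCOC(C)Oc1cc(OCOC)c(OC)c(OCOC)c1[Li] | intermediate (not isolated)
7 | 1-(1-ethoxyethoxy)-4-methoxy-3,5-bis(methoxymethoxy)-2-(3-methylbut-2-en-1-yl)benzene | CCOC(C)Oc1cc(OCOC)c(OC)c(OCOC)c1CC=C(C)C | intermediate
8 | [2-(1-ethoxyethoxy)-5-methoxy-4,6-bis(methoxymethoxy)-3-(3-methylbut-2-en-1-yl)phenyl]lithium | CCOC(C)Oc1c([Li])c(OCOC)c(OC)c(OCOC)c1CC=C(C)C | intermediate (not isolated)
9 | 1-[2-(1-ethoxyethoxy)-5-methoxy-4,6-bis(methoxymethoxy)-3-(3-methylbut-2-en-1-yl)phenyl]ethan-1-one | CC(=O)c1c(OC(C)OCC)c(CC=C(C)C)c(OCOC)c(OC)c1OCOC | intermediate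
10 | salicylaldehyde (2-hydroxybenzaldehyde) | O=Cc1ccccc1O | starting material
11 | 2-(1-ethoxyethoxy)benzaldehyde | CCOC(C)Oc1ccccc1C=O | intermediate
12 | (E)-1-[2-(1-ethoxyethoxy)-5-methoxy-4,6-bis(methoxymethoxy)-3-(3-methylbut-2-en-1-yl)phenyl]-3-[2-(1-ethoxyethoxy)phenyl]prop-2-en-1-one | CCOC(C)Oc1ccccc1/C=C/C(=O)c1c(OC(C)OCC)c(CC=C(C)C)c(OCOC)c(OC)c1OCOC | intermediate
13 | [2-(1-ethoxyethoxy)-5-methoxy-4,6-bis(methoxymethoxy)-3-(3-methylbut-2-en-1-yl)phenyl][(2R,3S)-3-[2-(1-ethoxyethoxy)phenyl]oxiran-2-yl]methanone | O=C([C@@H]1O[C@H]1c1ccccc1OC(C)OCC)c1c(OC(C)OCC)c(CC=C(C)C)c(OCOC)c(OC)c1OCOC | intermediate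
14 | [2-hydroxy-5-methoxy-4,6-bis(methoxymethoxy)-3-(3-methylbut-2-en-1-yl)phenyl][(2R,3S)-3-(2-hydroxyphenyl)oxiran-2-yl]methanone | O=C([C@@H]1O[C@H]1c1ccccc1O)c1c(O)c(CC=C(C)C)c(OCOC)c(OC)c1OCOC | intermediate (not isolated)
15 | (2R)-2-hydroxy-1-[2-hydroxy-5-methoxy-4,6-bis(methoxymethoxy)-3-(3-methylbut-2-en-1-yl)phenyl]-3-(6-oxocyclohexa-2,4-dien-1-ylidene)propan-1-one (alkene geometry not defined) | COCOc1c(OC)c(OCOC)c(CC=C(C)C)c(O)c1C(=O)[C@H](O)C=C1C=CC=CC1=O | intermediate (not isolated)
16 | (2R,3R)-3-hydroxy-2-(2-hydroxyphenyl)-6-methoxy-5,7-bis(methoxymethoxy)-8-(3-methylbut-2-en-1-yl)-2,3-dihydro-4H-chromen-4-one | COc1c(OCOC)c(CC=C(C)C)c2c(c1OCOC)C(=O)[C@H](O)[C@@H](c1ccccc1O)O2 | intermediate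
17 | floranol, (2R,3R)-3,5,7-trihydroxy-2-(2-hydroxyphenyl)-6-methoxy-8-(3-methylbut-2-en-1-yl)-2,3-dihydro-4H-chromen-4-one | COc1c(O)c(CC=C(C)C)c2c(c1O)C(=O)[C@H](O)[C@@H](c1ccccc1O)O2 | target

**Step count and risks**

Total steps: 10. Longest linear sequence: 9 steps (steps 1–5 and 7–10, from 2-methoxyresorcinol).

The three steps most likely to fail:

1. Step 8 (epoxidation). The 2,6-dioxygenated aroyl group is crowded and twisted out of conjugation, so hydroperoxide addition may be slow and the facial selectivity on the polypeptide may be poor. Fallback, setting out from 7 and 11 and returning at 13: the stereocenters are set on a small, unhindered enamide and the ketone is made by acylation instead of condensation. Aldehyde 11 is homologated by a Horner–Wadsworth–Emmons reaction with diethyl (2-morpholino-2-oxoethyl)phosphonate (LiCl, DBU, MeCN) to (E)-3-[2-(1-ethoxyethoxy)phenyl]-1-(morpholin-4-yl)prop-2-en-1-one F1. This is epoxidised with a lanthanide–BINOL–Ph3As=O catalyst and TBHP, the BINOL enantiomer being chosen for the 2R,3S series, to [(2R,3S)-3-[2-(1-ethoxyethoxy)phenyl]oxiran-2-yl](morpholin-4-yl)methanone F2. Aryllithium 8, generated from 7 as in step 5, is then acylated by F2 at −78 °C, which should give epoxy ketone 13 directly.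

2. Step 9 (ring closure). The quinone methide may lose the proton at Cα (tautomerisation to the achiral α-hydroxy enone, eroding C3), may be captured by ethanol, or the A-ring phenoxide may attack Cα in a 5-exo mode. Fallback, setting out from 9 and 10 and returning at 17: the ring-B oxygen stays capped so that no quinone methide can form and the closure is the classical stereospecific epoxide opening. Salicylaldehyde 10 is converted (NaH, MOMCl) into 2-(methoxymethoxy)benzaldehyde F3. Claisen–Schmidt condensation with 9 gives (E)-1-[2-(1-ethoxyethoxy)-5-methoxy-4,6-bis(methoxymethoxy)-3-(3-methylbut-2-en-1-yl)phenyl]-3-[2-(methoxymethoxy)phenyl]prop-2-en-1-one F4. Poly-L-leucine epoxidation as in step 8 gives [2-(1-ethoxyethoxy)-5-methoxy-4,6-bis(methoxymethoxy)-3-(3-methylbut-2-en-1-yl)phenyl][(2R,3S)-3-[2-(methoxymethoxy)phenyl]oxiran-2-yl]methanone F5. PPTS/EtOH removes only the EE group to give [2-hydroxy-5-methoxy-4,6-bis(methoxymethoxy)-3-(3-methylbut-2-en-1-yl)phenyl][(2R,3S)-3-[2-(methoxymethoxy)phenyl]oxiran-2-yl]methanone F6. Catalytic CSA in CH2Cl2 at 0 °C should close ring C by anti 6-endo opening at the ortho-alkoxybenzylic carbon to (2R,3R)-3-hydroxy-6-methoxy-5,7-bis(methoxymethoxy)-2-[2-(methoxymethoxy)phenyl]-8-(3-methylbut-2-en-1-yl)-2,3-dihydro-4H-chromen-4-one F7. The three MOM groups are then removed under the conditions of step 10 to give 17.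

3. Step 10 (MOM removal). Protic acid may ionise the C2–O1 bond through the free ring-B phenol (ring opening and re-closure onto the newly freed O5, i.e. regiochemical scrambling) and may add the 7-OH across the prenyl alkene. Fallback, setting out from 16 and returning at 17: ring C is locked before deprotection and the acetals are cleaved aprotically. The ring-B phenol of 16 is acetylated selectively (Ac2O 1.05 equiv, pyridine, CH2Cl2, 0 °C) to 2-[(2R,3R)-3-hydroxy-6-methoxy-5,7-bis(methoxymethoxy)-8-(3-methylbut-2-en-1-yl)-4-oxo-3,4-dihydro-2H-chromen-2-yl]phenyl acetate F8; an acylated 2'-oxygen can no longer expel O1. The MOM ethers are cleaved with TMSBr (CH2Cl2, 4 Å MS, −30 °C, then aqueous NaHCO3) to 2-[(2R,3R)-3,5,7-trihydroxy-6-methoxy-8-(3-methylbut-2-en-1-yl)-4-oxo-3,4-dihydro-2H-chromen-2-yl]phenyl acetate F9. The aryl acetate is then removed under near-neutral conditions (NH4OAc, aqueous MeOH, rt) to give 17.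

**Further compounds**

F1 | step 8 | (E)-3-[2-(1-ethoxyethoxy)phenyl]-1-(morpholin-4-yl)prop-2-en-1-one | CCOC(C)Oc1ccccc1/C=C/C(=O)N1CCOCC1
F2 | step 8 | [(2R,3S)-3-[2-(1-ethoxyethoxy)phenyl]oxiran-2-yl](morpholin-4-yl)methanone | O=C([C@@H]1O[C@H]1c1ccccc1OC(C)OCC)N1CCOCC1
F3 | step 9 | 2-(methoxymethoxy)benzaldehyde | COCOc1ccccc1C=O
F4 | step 9 | (E)-1-[2-(1-ethoxyethoxy)-5-methoxy-4,6-bis(methoxymethoxy)-3-(3-methylbut-2-en-1-yl)phenyl]-3-[2-(methoxymethoxy)phenyl]prop-2-en-1-one | COCOc1ccccc1/C=C/C(=O)c1c(OC(C)OCC)c(CC=C(C)C)c(OCOC)c(OC)c1OCOC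
F5 | step 9 | [2-(1-ethoxyethoxy)-5-methoxy-4,6-bis(methoxymethoxy)-3-(3-methylbut-2-en-1-yl)phenyl][(2R,3S)-3-[2-(methoxymethoxy)phenyl]oxiran-2-yl]methanone | O=C([C@@H]1O[C@H]1c1ccccc1OCOC)c1c(OC(C)OCC)c(CC=C(C)C)c(OCOC)c(OC)c1OCOC
F6 | step 9 | [2-hydroxy-5-methoxy-4,6-bis(methoxymethoxy)-3-(3-methylbut-2-en-1-yl)phenyl][(2R,3S)-3-[2-(methoxymethoxy)phenyl]oxiran-2-yl]methanone | O=C([C@@H]1O[C@H]1c1ccccc1OCOC)c1c(O)c(CC=C(C)C)c(OCOC)c(OC)c1OCOC
F7 | step 9 | (2R,3R)-3-hydroxy-6-methoxy-5,7-bis(methoxymethoxy)-2-[2-(methoxymethoxy)phenyl]-8-(3-methylbut-2-en-1-yl)-2,3-dihydro-4H-chromen-4-one | COc1c(OCOC)c(CC=C(C)C)c2c(c1OCOC)C(=O)[C@H](O)[C@@H](c1ccccc1OCOC)O2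
F8 | step 10 | 2-[(2R,3R)-3-hydroxy-6-methoxy-5,7-bis(methoxymethoxy)-8-(3-methylbut-2-en-1-yl)-4-oxo-3,4-dihydro-2H-chromen-2-yl]phenyl acetate | COc1c(OCOC)c(CC=C(C)C)c2c(c1OCOC)C(=O)[C@H](O)[C@@H](c1ccccc1OC(C)=O)O2
F9 | step 10 | 2-[(2R,3R)-3,5,7-trihydroxy-6-methoxy-8-(3-methylbut-2-en-1-yl)-4-oxo-3,4-dihydro-2H-chromen-2-yl]phenyl acetate | COc1c(O)c(CC=C(C)C)c2c(c1O)C(=O)[C@H](O)[C@@H](c1ccccc1OC(C)=O)O2
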